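The chair opened the meeting with the charges of the flasks, which differ in the substrate charged, and with the two earlier runs.

| setting | red | violet | Wednesday's | Monday's | Tuesday's | Friday's | Thursday's |
|---|---|---|---|---|---|---|---|
| substrate | 0.0056 M | 0.40 M | 0.0080 M | 0.020 M | 0.060 M | 0.20 M | 0.60 M |
| reagent | 0.50 M | 0.50 M | 0.500 M | 0.500 M | 0.500 M | 0.500 M | 0.500 M |
| free catalyst | 20 mM | 20 mM | 20 mM | 20 mM | 20 mM | 20 mM | 20 mM |
| second catalyst | 4 mM | 4 mM | 4.0 mM | 4.0 mM | 4.0 mM | 4.0 mM | 4.0 mM |
| remark | run made earlier | run made earlier |  |  |  |  |  |
| time |  |  | 2.5 d | 2.5 d | 2.5 d | 2.5 d | 2.5 d |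

| run | time / d | target / % | substrate / % |
|---|---|---|---|
| red | 0.208 | 16 | 1 |
| red | 0.625 | 50 | 0 |
| red | 1.25 | 74 | 3 |
| red | 1.67 | 82 | 0 |
| red | 2.50 | 94 | 0 |
| violet | 0.500 | 5 | 0 |
| violet | 1.04 | 11 | 2 |
| violet | 1.67 | 12 | 0 |
| violet | 2.08 | 15 | 0 |
| violet | 2.50 | 18 | 0 |

(readings scatter by 2 percentage points)

- what was read earlier has a scatter of 2 percentage points, one standard deviation
- "hardly changes" means that all values lie within two and a half points (for a concentration: within two and a half percent of the largest)

* [target] at the end for Wednesday's, Monday's, Tuesday's, Friday's, Thursday's, in this order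
* how the row runs (falls, then rises / hardly changes / rises all the way / falls all the way / rises, then falls)

The chair pointed out that the substrate readings of both runs lie between 0% and 3%, while target arrives over days, so the row is a question of how much target has arrived after 2.5 d.

The secretary, whose own reckoning this is, proposed solving each end and joining them. At the dilute end, the red run read target at 94% of its charge at the end of that time. Taking this share over gives 0.00752 M for Wednesday's and 0.0188 M for Monday's. At the concentrated end, the secretary read from the violet run the ceiling, the amount of target made in the time from a large substrate charge with this reagent and second catalyst: 0.0720 M. That figure rests on a reading with a scatter of 2 percentage points.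

Dividing the ceiling by the red share gives the charge at which the two ends meet, 0.0766 M. Tuesday's lies below it, so the secretary put that flask at 0.0564 M. Friday's and Thursday's lie above it, so the secretary put both at the ceiling.

The forecaster then reported 0.0075 M, 0.018 M, 0.044 M, 0.065 M and 0.072 M, a row that rises all the way, flattening towards 0.075 M. The stated ground was: “That indicates saturation of the second catalyst”. The secretary's figures differ from these, being higher for Tuesday's and for Friday's.

The flasks gave 0.00755 M, 0.0184 M, 0.0469 M, 0.0761 M and 0.0848 M, and the row rises all the way.

    reagent + catalyst intermediate → second catalyst + target (k = 0.820 L mol⁻¹ h⁻¹)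
    substrate + open intermediate → side product (k = 0.170 L mol⁻¹ h⁻¹)
    second catalyst + open intermediate ⇌ catalyst intermediate (K = 56.0 L mol⁻¹, k = 42.0 L mol⁻¹ h⁻¹)
    substrate + free catalyst → free catalyst + open intermediate (k = 51.0 L mol⁻¹ h⁻¹)

In Thursday's flask at 2.50 d, substrate stood at 0%, open intermediate at 76.5% of the charge, and catalyst intermediate, the resting state, held 94.6% of the second catalyst, while its step with reagent had made target to 1.18 times the ceiling. In Friday's flask at 2.50 d, catalyst intermediate held 81.4% of the second catalyst, open intermediate stood at 57.2% of the charge, and target had reached 1.06 times the ceiling.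

The earlier runs and the new flask stem from a simulated flask for substances that don't exist; scatter was added.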